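1. Final step: fluoride cleavage of two aryl silyl ethers. Chain carbons are numbered C1' (benzylic) to C17' (methyl); the chain sits on ring carbon C5.
2. Key disconnection: both alkenes of the skipped (Z,Z)-diene, C8'=C9' and C11'=C12', are cut in one operation. The locally symmetric C9'–C10'–C11' unit becomes a single C3 1,3-bis(phosphonium) linchpin that stitches two carbonyl partners together.
3. Ring-side partner (C1'–C8'): an 8-aryloctanal from bis-silylated 5-bromoresorcinol by B-alkyl Suzuki coupling (C5–C1' bond) with oct-7-en-1-ol, then oxidation.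
4. Carbinol-side partner (C12'–C17'): the lactol of (S)-5-hydroxyhexanal, from (S)-propylene oxide (source of C16') by butenyl Grignard opening and ozonolysis. It brings the C16' hydroxyl in unprotected.
5. No ring is formed: the resorcinol ring is bought, and the only cyclic intermediate, the lactol, is opened in the key step.

Key step: step 6

Remark: the target is read as 5-[(8Z,11Z,16S)-16-hydroxyheptadeca-8,11-dien-1-yl]benzene-1,3-diol. 5-Bromoresorcinol, oct-7-en-1-ol, (S)-propylene oxide, but-3-enylmagnesium bromide solution and propane-1,3-diylbis(triphenylphosphonium) dibromide are assumed to be commercial. The anomeric mixture of the lactol is of no consequence, because the anomeric carbon becomes the sp2 carbon C12'.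

**Step 1**
Reactants: 1 5-bromobenzene-1,3-diol
Product: 2 1-bromo-3,5-bis(triisopropylsilyloxy)benzene
Conditions: TIPSCl (2.4 equiv), imidazole (5 equiv), DMF, rt
Reagents that add atoms: chlorotriisopropylsilane (TIPSCl), CC(C)[Si](Cl)(C(C)C)C(C)C
Why: Imidazole-promoted O-silylation of both phenols should mask the acidic OH groups as TIPS ethers that tolerate aqueous phosphate, amide base and ylides and are later removed by fluoride.

**Step 2**
Reactants: 2 1-bromo-3,5-bis(triisopropylsilyloxy)benzene; 3 oct-7-en-1-ol
Product: 5 8-[3,5-bis(triisopropylsilyloxy)phenyl]octan-1-ol, via O-borylated alkylborane 4 (not isolated)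
Conditions: 3 (1.3 equiv), 9-BBN (2.8 equiv), THF, 0 °C to rt; then 2, Pd(dppf)Cl2 (3 mol %), aq. K3PO4 (3 equiv), THF–DMF, 60 °C
Reagents that add atoms: none
Why: Anti-Markovnikov hydroboration of the terminal alkene with 9-BBN followed by B-alkyl Suzuki–Miyaura coupling with the aryl bromide should form the C5–C1' bond, the second equivalent of borane being consumed by the free hydroxyl as a borinate that is hydrolysed on work-up.

**Step 3**
Reactants: 5 8-[3,5-bis(triisopropylsilyloxy)phenyl]octan-1-ol
Product: 6 8-[3,5-bis(triisopropylsilyloxy)phenyl]octanal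
Conditions: TEMPO (10 mol %), PhI(OAc)2 (1.2 equiv), CH2Cl2, rt
Reagents that add atoms: none
Why: The TEMPO/oxoammonium oxidation of a primary alcohol should stop cleanly at the aldehyde under nearly neutral conditions that leave the aryl silyl ethers untouched.

**Step 4**
Reactants: 7 (S)-2-methyloxirane; 8 but-3-en-1-ylmagnesium bromide
Product: 9 (S)-hept-6-en-2-ol
Conditions: CuI (10 mol %), THF, −40 to 0 °C; aq. NH4Cl
Reagents that add atoms: none
Why: Copper-catalysed SN2 opening of the terminal epoxide by the Grignard reagent occurs at the unsubstituted carbon, so the C–O stereocentre is not touched and the (S) configuration of C16' is carried over from 7.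

**Step 5**
Reactants: 9 (S)-hept-6-en-2-ol
Product: 11 (6S)-6-methyltetrahydro-2H-pyran-2-ol, via secondary ozonide 10 (not isolated)
Conditions: O3, CH2Cl2, −78 °C; PPh3 (1.1 equiv), −78 °C to rt
Reagents that add atoms: ozone, [O-][O+]=O
Why: Criegee ozonolysis of the terminal alkene and reduction of the ozonide with PPh3 should give (S)-5-hydroxyhexanal, which closes spontaneously to the six-membered lactol without involving the carbinol stereocentre.

**Step 6**
Reactants: 6 8-[3,5-bis(triisopropylsilyloxy)phenyl]octanal; 12 propane-1,3-diylbis(triphenylphosphonium) dibromide; 11 (6S)-6-methyltetrahydro-2H-pyran-2-ol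
Product: 17 (2S,6Z,9Z)-17-[3,5-bis(triisopropylsilyloxy)phenyl]heptadeca-6,9-dien-2-ol, via mono-ylide 13 (not isolated), via Z-homoallylic phosphonium bromide 14 (not isolated), via homoallylic ylide 15 (not isolated), via sodium lactolate 16 (not isolated)
Conditions: 12 (1.05 equiv), NaHMDS (1.0 equiv), THF–DMPU, 0 °C to rt; 6 (1.0 equiv), −78 to 0 °C; NaHMDS (1.0 equiv), −78 °C; 16 [from 11 (1.3 equiv), NaHMDS (1.3 equiv), THF, −78 °C], −78 °C to rt; AcOH, H2O
Reagents that add atoms: none
Why: Mono-deprotonation of the C3 bis(phosphonium) salt gives the non-stabilised ylide 13, which adds to aldehyde 6 through the kinetically controlled, puckered [2+2] transition state of a lithium-free Wittig olefination and collapses with loss of Ph3P=O to the Z-alkene 14 (C8'=C9'); a second deprotonation turns the remaining phosphonium terminus into the β,γ-unsaturated ylide 15, which olefinates the ring-opened form of lactolate 16 in the same way to form C11'=C12'. The closest known reaction type is the one-pot sequential double Wittig olefination of α,ω-bis(phosphonium) salts with two different aldehydes, as used for all-Z skipped polyenes, combined with the Wittig olefination of lactols that releases the chain hydroxyl. No ring is closed; the step joins three chains at two C=C bonds and delivers all seventeen chain carbons with the carbinol unprotected. Both Z geometries are set by kinetic control (sodium counter-ion, THF–DMPU, −78 °C, no lithium salts), the usual outcome for non-stabilised and homoallylic ylides, while the C16' stereocentre is remote from every reacting centre and is carried through unchanged from 11. The selectivity the step needs is differentiation of the two constitutionally equivalent phosphonium termini, which is secured by one equivalent of base per stage (the dication is more acidic than the ylide–phosphonium monocation, so proton exchange should funnel the mixture to 13) and by completing the first olefination before the second base charge. Any symmetrical double-olefination products differ grossly in polarity from 17 (a hydroxyl-free bis-arene and an arene-free diol), and the lactol is added as its sodium salt so that its OH does not quench ylide 15.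

**Step 7**
Reactants: 17 (2S,6Z,9Z)-17-[3,5-bis(triisopropylsilyloxy)phenyl]heptadeca-6,9-dien-2-ol
Product: 18 Hansfordiol D, 5-[(8Z,11Z,16S)-16-hydroxyheptadeca-8,11-dien-1-yl]benzene-1,3-diol
Conditions: TBAF (2.5 equiv), AcOH (2.5 equiv), THF, 0 °C, under argon
Reagents that add atoms: none
Why: Fluoride-mediated desilylation should cleave both aryl Si–O bonds (phenoxide is a good leaving group on silicon) under buffered conditions that affect neither the skipped Z,Z-diene nor the secondary carbinol.

**Compound list**

1 | 5-bromobenzene-1,3-diol (5-bromoresorcinol) | Oc1cc(O)cc(Br)c1 | starting material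
2 | 1-bromo-3,5-bis(triisopropylsilyloxy)benzene | Brc1cc(O[Si](C(C)C)(C(C)C)C(C)C)cc(O[Si](C(C)C)(C(C)C)C(C)C)c1 | intermediate
3 | oct-7-en-1-ol | OCCCCCCC=C | starting material
4 | 9-{8-[(9-borabicyclo[3.3.1]nonan-9-yl)oxy]octyl}-9-borabicyclo[3.3.1]nonane | B1(CCCCCCCCOB2C3CCCC2CCC3)C2CCCC1CCC2 | intermediate (not isolated)
5 | 8-[3,5-bis(triisopropylsilyloxy)phenyl]octan-1-ol | OCCCCCCCCc1cc(O[Si](C(C)C)(C(C)C)C(C)C)cc(O[Si](C(C)C)(C(C)C)C(C)C)c1 | intermediate
6 | 8-[3,5-bis(triisopropylsilyloxy)phenyl]octanal | O=CCCCCCCCc1cc(O[Si](C(C)C)(C(C)C)C(C)C)cc(O[Si](C(C)C)(C(C)C)C(C)C)c1 | intermediate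
7 | (S)-2-methyloxirane ((S)-propylene oxide) | C[C@H]1CO1 | starting material
8 | but-3-en-1-ylmagnesium bromide | C=CCC[Mg]Br | starting material
9 | (S)-hept-6-en-2-ol | C[C@H](O)CCCC=C | intermediate
10 | (2S)-5-(1,2,4-trioxolan-3-yl)pentan-2-ol (secondary ozonide) | C[C@H](O)CCCC1OCOO1 | intermediate (not isolated)
11 | (6S)-6-methyltetrahydro-2H-pyran-2-ol (lactol of (S)-5-hydroxyhexanal, anomeric mixture) | C[C@H]1CCCC(O)O1 | intermediate
12 | propane-1,3-diylbis(triphenylphosphonium) dibromide | [Br-].[Br-].c1ccccc1[P+](c1ccccc1)(c1ccccc1)CCC[P+](c1ccccc1)(c1ccccc1)c1ccccc1 | starting material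
13 | [3-(triphenylphosphonio)propylidene]triphenylphosphorane bromide (mono-ylide) | [Br-].C(=P(c1ccccc1)(c1ccccc1)c1ccccc1)CC[P+](c1ccccc1)(c1ccccc1)c1ccccc1 | intermediate (not isolated)
14 | {(3Z)-11-[3,5-bis(triisopropylsilyloxy)phenyl]undec-3-en-1-yl}triphenylphosphonium bromide | [Br-].c1ccccc1[P+](c1ccccc1)(c1ccccc1)CC/C=C\CCCCCCCc1cc(O[Si](C(C)C)(C(C)C)C(C)C)cc(O[Si](C(C)C)(C(C)C)C(C)C)c1 | intermediate (not isolated)
15 | {(3Z)-11-[3,5-bis(triisopropylsilyloxy)phenyl]undec-3-en-1-ylidene}triphenylphosphorane | C(=P(c1ccccc1)(c1ccccc1)c1ccccc1)C/C=C\CCCCCCCc1cc(O[Si](C(C)C)(C(C)C)C(C)C)cc(O[Si](C(C)C)(C(C)C)C(C)C)c1 | intermediate (not isolated)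
16 | sodium (6S)-6-methyltetrahydro-2H-pyran-2-olate (ring-chain tautomer of sodium (S)-6-oxohexan-2-olate) | C[C@H]1CCCC([O-])O1.[Na+] | intermediate (not isolated)
17 | (2S,6Z,9Z)-17-[3,5-bis(triisopropylsilyloxy)phenyl]heptadeca-6,9-dien-2-ol | C[C@H](O)CCC/C=C\C/C=C\CCCCCCCc1cc(O[Si](C(C)C)(C(C)C)C(C)C)cc(O[Si](C(C)C)(C(C)C)C(C)C)c1 | intermediate
18 | Hansfordiol D, 5-[(8Z,11Z,16S)-16-hydroxyheptadeca-8,11-dien-1-yl]benzene-1,3-diol | C[C@H](O)CCC/C=C\C/C=C\CCCCCCCc1cc(O)cc(O)c1 | target

**Total step count:** 7
**Longest linear sequence:** 5 steps (steps 1, 2, 3, 6, 7)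

**Steps most likely to fail**

Step 6. The two phosphonium termini may not be differentiated cleanly: over-deprotonation of the poorly soluble salt to the bis-ylide would lead to statistical double olefination, and the oxido-aldehyde stage may erode the Z-selectivity. The fallback replaces the linchpin by a stepwise construction of the same phosphonium salt. It sets out from 6: Wittig olefination with the ylide of commercial [3-(tert-butyldimethylsilyloxy)propyl]triphenylphosphonium bromide (NaHMDS, THF, −78 °C) should give tert-butyl{[(3Z)-11-[3,5-bis(triisopropylsilyloxy)phenyl]undec-3-en-1-yl]oxy}dimethylsilane F1. Direct conversion of the alkyl silyl ether into the bromide with Ph3PBr2 (CH2Cl2, 0 °C) should give 1-[(8Z)-11-bromoundec-8-en-1-yl]-3,5-bis(triisopropylsilyloxy)benzene F2. Quaternisation with PPh3 (MeCN, 80 °C) then comes back to the route at 14, now isolated, from which the second half of step 6 (NaHMDS, then 16) continues to 17.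

Step 2. The aryl silyl ethers may hydrolyse in hot aqueous phosphate, and the O-borylated alkylborane may transmetalate slowly and be lost to protodeboronation. The fallback replaces the sp3–sp2 coupling by an sp–sp2 coupling under anhydrous amine conditions. It sets out from 2: Sonogashira coupling with commercial oct-7-yn-1-ol (PdCl2(PPh3)2, CuI, Et3N, 70 °C) should give 8-[3,5-bis(triisopropylsilyloxy)phenyl]oct-7-yn-1-ol F3. Full hydrogenation of the alkyne (H2, Pd/C, EtOAc, rt) comes back to the route at 5.

Step 5. The small, volatile, water-miscible lactol may be lost during isolation, and the hemiacetal may be over-oxidised to the lactone during ozonide reduction. The fallback avoids the lactol and carries the carbinol as a silyl ether. It sets out from 9: silylation (TBSCl, imidazole, DMF) should give (S)-tert-butyl(hept-6-en-2-yloxy)dimethylsilane F4. Ozonolysis with reductive work-up (O3, CH2Cl2, −78 °C; PPh3) should give (S)-5-(tert-butyldimethylsilyloxy)hexanal F5. F5 is used in place of 16 in the second stage of step 6 (no extra base needed) and should give tert-butyl{[(2S,6Z,9Z)-17-[3,5-bis(triisopropylsilyloxy)phenyl]heptadeca-6,9-dien-2-yl]oxy}dimethylsilane F6. Global desilylation (TBAF, 4 equiv, THF, rt) comes back to the route at 18.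

**Further compounds**

F1 | step 6 | tert-butyl{[(3Z)-11-[3,5-bis(triisopropylsilyloxy)phenyl]undec-3-en-1-yl]oxy}dimethylsilane | CC(C)(C)[Si](C)(C)OCC/C=C\CCCCCCCc1cc(O[Si](C(C)C)(C(C)C)C(C)C)cc(O[Si](C(C)C)(C(C)C)C(C)C)c1
F2 | step 6 | 1-[(8Z)-11-bromoundec-8-en-1-yl]-3,5-bis(triisopropylsilyloxy)benzene | BrCC/C=C\CCCCCCCc1cc(O[Si](C(C)C)(C(C)C)C(C)C)cc(O[Si](C(C)C)(C(C)C)C(C)C)c1
F3 | step 2 | 8-[3,5-bis(triisopropylsilyloxy)phenyl]oct-7-yn-1-ol | OCCCCCCC#Cc1cc(O[Si](C(C)C)(C(C)C)C(C)C)cc(O[Si](C(C)C)(C(C)C)C(C)C)c1
F4 | step 5 | (S)-tert-butyl(hept-6-en-2-yloxy)dimethylsilane | C[C@H](O[Si](C)(C)C(C)(C)C)CCCC=C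
F5 | step 5 | (S)-5-(tert-butyldimethylsilyloxy)hexanal | C[C@H](O[Si](C)(C)C(C)(C)C)CCCC=O
F6 | step 5 | tert-butyl{[(2S,6Z,9Z)-17-[3,5-bis(triisopropylsilyloxy)phenyl]heptadeca-6,9-dien-2-yl]oxy}dimethylsilane | C[C@H](O[Si](C)(C)C(C)(C)C)CCC/C=C\C/C=C\CCCCCCCc1cc(O[Si](C(C)C)(C(C)C)C(C)C)cc(O[Si](C(C)C)(C(C)C)C(C)C)c1
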